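## Analysis of the target

The target is a biflavone. Unit 1 is a 5,7-dihydroxy-4'-methoxyflavone and unit 2 is apigenin (5,7,4'-trihydroxyflavone). They are joined by one biaryl bond from C3' of ring B of unit 1 to C6'' of ring A of unit 2. There is no stereocentre. The C3'–C6'' axis carries three ortho substituents (the C4' methoxy group and the C5'' and C7'' hydroxyls) but no configuration is specified for it. Of five phenolic oxygens on three rings, only the one at C4' is methylated, so that oxygen must be distinguished from all the others. The two pyranones open when hydroxide or alkoxide adds at C2, and ethers at their peri positions (C5, C5'') are cleaved by strong Lewis acids. The phloroglucinol-type rings are easily oxidised and easily substituted by electrophiles. The difficulties are the hindered biaryl bond, the choice of C6'' over C8'' as the point of attachment, and the single methyl ether. C6'' and C8'' differ only in which oxygen of the phloroglucinol ring becomes the pyranone oxygen. The strategy rests on ring B of unit 1: C1' carries chromone C2, C3' the aryl group and C4' the oxygen. Oxygen is therefore para to the acceptor-bearing carbon and ortho to the aryl group, which is the pattern a 2-oxygenated 3-arylbutadiene gives with a conjugated alkyne.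

## Retrosynthetic reasoning

**33 to 32.** The four phenols are freed last. Cutting five O–benzyl bonds leads back to 32, whose only other ether is the C4' methyl ether. Hydrogenolysis tells the two kinds of ether apart, and no acidic or basic step is run on the free polyphenol.

**32 to 28 and 29.** The pyranone of unit 2 is cut at O1''–C2'' and C2''–C3''. This gives the ortho-hydroxyacetophenone 28 and the aroyl chloride 29, joined forward through the ester 30 and the diketone 31 (Baker–Venkataraman sequence). The cut is made here because 28 has one free phenol, the one para to the biaryl bond, so ring closure can only give the C6''-linked flavone.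

**28 to 25.** The bond from C4a'' to the acetyl carbon is cut next. Forward, the acetyl group is introduced through the iodide 26 and a cross-coupled enol ether 27, not by Lewis-acid acylation, because 25 holds benzyl ethers peri to a pyranone carbonyl. The two free positions on ring A of unit 2 in 25 are equivalent, so there is no regiochemical question. The acid that unmasks the ketone also removes the acetal from the neighbouring oxygen.

**25 to 22.** The C4' methyl ether is traced to the aryl silyl ether 23, through the phenol 24, which is the only free phenol present at that stage. Arene 23 is traced to the 1,4-cyclohexadiene 22 by adding back two hydrogens. Forward, a dehydrogenation turns the enol silane of 22 into the aryl silyl ether.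

**22 to 21 and 8.** This is the key disconnection. C1'–C2' and C5'–C6' of ring B of unit 1 are cut, giving the 2-silyloxy-3-arylbutadiene 21 and the ethynylchromone 8. The chromone of unit 1 then arrives complete. The hindered biaryl bond is already present in 21 as the bond from the aryl group to diene C3, so it is never made by cross-coupling. The forward reaction has to join the diene CH2 next to the siloxy carbon to the terminal alkyne carbon.

**21 to 15 and 16.** The diene comes from enone 20 by silylation of its only enolisable position. Enone 20 comes from the arylacetone 19 by methylenation of the benzylic carbon. Ketone 19 comes from alcohol 18, which is cut at the aryl–CH2 bond into the aryllithium 17 (from bromide 15) and the epoxide 16. This aryl–CH2 bond later becomes the biaryl bond.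

**15 to 9.** The bromide needs two benzyl ethers flanking bromine and a differently protected oxygen para to it. The para oxygen is introduced into 9 by sterically controlled C–H borylation and oxidation (10 to 12 through 11). The benzyl groups go on only afterwards (13 to 15 through 14), because benzyl ethers present during the borylation would offer competing unhindered arene C–H bonds.

**8 to 1 and 3.** The alkyne is taken back by one-carbon homologation to aldehyde 7, then to alcohol 6 and ester 5. The pyranone of 5 is cut into acetophenone 2 and the oxalate 3 (through 4). Compound 2 is the selectively dibenzylated form of 1.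

## Alternatives that were turned down

**Alternative 1:** Ring A of unit 2 is disconnected at O1''–C8a'' and C4''–C4a'' into an aryne and 3-[4-(benzyloxy)phenyl]propiolic acid A2.
- **Forward key step:** Fluoride releases the aryne from the ortho-silylaryl triflate A3, which already holds the biaryl bond and a dioxolane-masked aldehyde on ring B of unit 1. The carboxylate of A2 adds through oxygen and the aryl anion takes over the acyl group, giving the 2-hydroxyaryl ynone A1. A1 is then closed to the flavone, and the chromone of unit 1 is built afterwards from the aldehyde.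
- **For:** The benzyloxy group beside one aryne carbon sends the oxygen nucleophile to the remote carbon, so O1'' ends para to the biaryl bond without any protecting-group differentiation. On this point it is stronger than the chosen route, which spends an acetal group and steps 17 and 18 to place the acetyl group.
- **Against:** A3 is a hexasubstituted arene. Its tri-ortho-substituted biaryl bond, silyl group and triflate must all be installed first, which means a long linear sequence with a hindered cross-coupling. Acyl transfer competes with simple protonation to the aryl ester. The ynone must close 6-endo and not 5-exo. The second chromone must still be built on a molecule that already contains a flavone.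
- **Comparison:** The chosen route makes the hindered biaryl bond as an ordinary aryl–CH2 bond (step 10) and brings in the chromone of unit 1 ready-made.

**Alternative 2:** Ring A of unit 2 is disconnected at C4a''–C5'', C5''–C6'' and C7''–C8'' and is assembled on a preformed 2-aryl-4-pyranone.
- **Forward key step:** Irradiation of the diazo ketone A5 causes Wolff rearrangement to a pyranonyl ketene. [2+2] addition to the siloxyalkyne A6, ring opening of the cyclobutenone and 6π electrocyclisation (Danheiser benzannulation) give the flavone A4.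
- **For:** The fully substituted ring A forms in one operation with C5''–OH free, C7''–O silylated and the aryl group between them. For unit 2 it is shorter than the chosen route, which needs steps 17 to 20 to grow this pyranone.
- **Against:** A 4-pyranone is itself photoactive, so the Wolff step has competition. The 6π closure must use a C=C bond of a cross-conjugated vinylogous ester, for which there is no close analogy. A5 and A6 each need several steps, including diazo chemistry. The chromone of unit 1 again has to be built afterwards from a masked aldehyde.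
- **Comparison:** The chosen key step is thermal, ground-state chemistry between two stable partners, and its failure has a simple fallback.

**Alternative 3:** Ring B of unit 1 is disconnected at C2'–C3' and C4'–C5'.
- **Forward key step:** Methyl coumalate A8 and the aryl methoxyalkyne A9 undergo an inverse-demand [4+2] cycloaddition. Decarboxylative cycloreversion then gives the benzoate A7.
- **For:** Both partners are strongly polarised, so regiocontrol is at least as secure as in the chosen route. The methyl ether is placed directly and aromatisation is automatic, which saves the equivalent of steps 15 and 16. On these two points it is the stronger plan.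
- **Against:** A9 is an ynol ether on a 2,6-dialkoxyaryl group and is delicate to make and to heat. Its nucleophilic carbon is the one shielded by the twisted aryl group, and that carbon must attack C6 of A8. After the key step the chromone of unit 1 still has to be built from the ester with acetophenone 2 (hydrolysis, esterification, acyl shift, cyclisation), which uses up the saving.
- **Comparison:** The chosen route keeps the chromone in the dienophile and makes its diene from an enone by one silylation.

Key step: step 14

Remark on the chemistry: the C3'–C6'' axis is treated as freely rotating and no atroposelective step is planned. Propylene oxide is used as the racemate because the carbinol centre of 18 is oxidised away in step 11.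

## Route

Step 1
Reactants: 1 2,4,6-trihydroxyacetophenone
Product: 2 1-[2,4-bis(benzyloxy)-6-hydroxyphenyl]ethanone
Conditions: BnBr (2.05 equiv), K2CO3, DMF, rt
Reagents that add atoms: benzyl bromide, BrCc1ccccc1
Why: Williamson etherification. The para hydroxyl and one ortho hydroxyl are alkylated, while the second ortho hydroxyl is held in a hydrogen bond to the acetyl carbonyl and stays free.

Step 2
Reactants: 2 1-[2,4-bis(benzyloxy)-6-hydroxyphenyl]ethanone; 3 diethyl oxalate
Product: 5 ethyl 5,7-bis(benzyloxy)-4-oxo-4H-chromene-2-carboxylate, via diketo ester 4 (not isolated)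
Conditions: NaOEt, EtOH, 75 °C; then HCl, EtOH, 75 °C
Reagents that add atoms: none
Why: Claisen condensation of the acetophenone enolate with the oxalate gives the 2,4-dioxobutanoate 4. Acid then closes it onto the free phenol with loss of water, the standard chromone-2-carboxylate synthesis.

Step 3
Reactants: 5 ethyl 5,7-bis(benzyloxy)-4-oxo-4H-chromene-2-carboxylate
Product: 6 5,7-bis(benzyloxy)-2-(hydroxymethyl)-4H-chromen-4-one
Conditions: NaBH4, MeOH/THF, 0 °C
Reagents that add atoms: none
Why: Chemoselective borohydride reduction. The ester is activated by the electron-poor pyranone, whereas the C4 carbonyl is a vinylogous ester and much less electrophilic.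

Step 4
Reactants: 6 5,7-bis(benzyloxy)-2-(hydroxymethyl)-4H-chromen-4-one
Product: 7 5,7-bis(benzyloxy)-4-oxo-4H-chromene-2-carbaldehyde
Conditions: Dess–Martin periodinane, CH2Cl2, rt
Reagents that add atoms: none
Why: Dess–Martin oxidation of a primary alcohol to the aldehyde under near-neutral conditions that leave the pyranone and the benzyl ethers alone.

Step 5
Reactants: 7 5,7-bis(benzyloxy)-4-oxo-4H-chromene-2-carbaldehyde
Product: 8 5,7-bis(benzyloxy)-2-ethynyl-4H-chromen-4-one
Conditions: dimethyl (1-diazo-2-oxopropyl)phosphonate, NaOMe (1.0 equiv), THF, –78 °C; then 7, –78 °C to rt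
Reagents that add atoms: dimethyl (1-diazo-2-oxopropyl)phosphonate, COP(=O)(OC)C(=[N+]=[N-])C(C)=O
Why: Seyferth–Gilbert homologation in its Ohira–Bestmann form: the diazomethylphosphonate anion olefinates the aldehyde, and loss of nitrogen with a 1,2-hydrogen shift gives the terminal alkyne. Making the anion with one equivalent of methoxide at low temperature leaves no free alkoxide to add to chromone C2 or to the product.

Step 6
Reactants: 9 2-bromoresorcinol
Product: 10 2-bromo-1,3-bis(tert-butyldimethylsilyloxy)benzene
Conditions: TBSCl, imidazole, DMF, rt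
Reagents that add atoms: tert-butyldimethylsilyl chloride, CC(C)(C)[Si](C)(C)Cl
Why: Standard silylation of both phenols. Silyl groups are used here because benzyl groups would offer unhindered arene C–H bonds to the borylation catalyst of step 7.

Step 7
Reactants: 10 2-bromo-1,3-bis(tert-butyldimethylsilyloxy)benzene
Product: 12 4-bromo-3,5-bis(tert-butyldimethylsilyloxy)phenol, via arylboronate 11 (not isolated)
Conditions: [Ir(OMe)(cod)]2 (cat.), 4,4'-di-tert-butyl-2,2'-bipyridine, B2pin2, THF, 80 °C; then Oxone (2KHSO5·KHSO4·K2SO4), acetone/H2O, 0 °C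
Reagents that add atoms: bis(pinacolato)diboron, CC1(C)OB(B2OC(C)(C)C(C)(C)O2)OC1(C)C (boron is carried only in 11); potassium peroxymonosulfate, [K+].[O-]OS(=O)(=O)O
Why: Iridium-catalysed C–H borylation is governed by sterics, and C5 is the only C–H bond without an ortho substituent. Oxidation of the C–B bond in the same flask gives the phenol; the aryl bromide is tolerated.

Step 8
Reactants: 12 4-bromo-3,5-bis(tert-butyldimethylsilyloxy)phenol
Product: 13 2-bromo-1,3-bis(tert-butyldimethylsilyloxy)-5-(methoxymethoxy)benzene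
Conditions: MOMCl, i-Pr2NEt, CH2Cl2, 0 °C to rt
Reagents that add atoms: chloromethyl methyl ether, COCCl
Why: Alkylation of the single free phenol. This acetal marks the oxygen that later becomes O1'' of unit 2 and can be removed in the presence of benzyl and methyl ethers.

Step 9
Reactants: 13 2-bromo-1,3-bis(tert-butyldimethylsilyloxy)-5-(methoxymethoxy)benzene
Product: 15 1,3-bis(benzyloxy)-2-bromo-5-(methoxymethoxy)benzene, via resorcinol 14 (not isolated)
Conditions: Bu4NF, THF, 0 °C; then BnBr, DMF, rt
Reagents that add atoms: benzyl bromide, BrCc1ccccc1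
Why: Fluoride cleaves both aryl silyl ethers, and the tetrabutylammonium phenoxides are benzylated in the same flask (Williamson etherification), so the air-sensitive diol is not handled. Removing silicon here also excludes silyl migration in the lithiation of step 10.

Step 10
Reactants: 15 1,3-bis(benzyloxy)-2-bromo-5-(methoxymethoxy)benzene; 16 propylene oxide (racemic)
Product: 18 rac-1-[2,6-bis(benzyloxy)-4-(methoxymethoxy)phenyl]propan-2-ol, via aryllithium 17 (not isolated)
Conditions: n-BuLi, THF, –78 °C; then 16, BF3·OEt2, –78 °C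
Reagents that add atoms: n-butyllithium, [Li]CCCC (supplies the lithium of 17 only)
Why: Bromine–lithium exchange at –78 °C is faster than benzylic deprotonation. The aryllithium opens the epoxide, activated by BF3, at its unsubstituted carbon by SN2. The carbinol centre is racemic and is removed in step 11.

Step 11
Reactants: 18 rac-1-[2,6-bis(benzyloxy)-4-(methoxymethoxy)phenyl]propan-2-ol
Product: 19 1-[2,6-bis(benzyloxy)-4-(methoxymethoxy)phenyl]propan-2-one
Conditions: Dess–Martin periodinane, CH2Cl2, rt
Reagents that add atoms: none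
Why: Dess–Martin oxidation of the secondary alcohol. The aryl acetal and the benzyl ethers tolerate the acetic acid released at room temperature.

Step 12
Reactants: 19 1-[2,6-bis(benzyloxy)-4-(methoxymethoxy)phenyl]propan-2-one
Product: 20 3-[2,6-bis(benzyloxy)-4-(methoxymethoxy)phenyl]but-3-en-2-one
Conditions: Me2NCH2NMe2, Ac2O, DMF, 40 °C
Reagents that add atoms: bis(dimethylamino)methane, CN(C)CN(C)C (supplies the CH2 group)
Why: Mannich-type α-methylenation. The aminal and the anhydride give a methyleneiminium acetate, the ketone reacts through its more substituted and more acidic benzylic enol, and the amine is then eliminated to give the 1,1-disubstituted enone.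

Step 13
Reactants: 20 3-[2,6-bis(benzyloxy)-4-(methoxymethoxy)phenyl]but-3-en-2-one
Product: 21 2-(tert-butyldimethylsilyloxy)-3-[2,6-bis(benzyloxy)-4-(methoxymethoxy)phenyl]buta-1,3-diene
Conditions: TBSOTf, Et3N, CH2Cl2, 0 °C
Reagents that add atoms: tert-butyldimethylsilyl trifluoromethanesulfonate, CC(C)(C)[Si](C)(C)OS(=O)(=O)C(F)(F)F
Why: Soft enolisation. The methyl group is the only enolisable position of the enone, so O-silylation with the triflate and an amine base gives the 2-silyloxydiene as one regioisomer.

Step 14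
Reactants: 21 2-(tert-butyldimethylsilyloxy)-3-[2,6-bis(benzyloxy)-4-(methoxymethoxy)phenyl]buta-1,3-diene; 8 5,7-bis(benzyloxy)-2-ethynyl-4H-chromen-4-one
Product: 22 5,7-bis(benzyloxy)-2-{5-[2,6-bis(benzyloxy)-4-(methoxymethoxy)phenyl]-4-(tert-butyldimethylsilyloxy)cyclohexa-1,4-dien-1-yl}-4H-chromen-4-one
Conditions: 21 (1.5 equiv), BHT (cat.), toluene, 120–130 °C, sealed tube, base-washed glass; crude product used directly
Reagents that add atoms: none
Why: The electron-rich 2-silyloxydiene 21 (raised HOMO) and the alkyne of 8, polarised through C2=C3 of the pyranone towards the C4 carbonyl (lowered LUMO), should combine in a thermal, concerted but asynchronous normal-demand Diels–Alder reaction; the closest known reaction type is the [4+2] addition of 2-silyloxy-1,3-dienes to alkynones and propiolates followed by dehydrogenation to the arene. Ring B of unit 1 is closed as a six-membered carbocycle by the cycloaddition itself, both new sigma bonds (C1'–C2' and C5'–C6') forming in one step across the s-cis diene. No stereocentre is created, because both new sp3 carbons are CH2 groups. The step needs regioselectivity: the largest HOMO coefficient is on the CH2 next to the siloxy carbon and the largest LUMO coefficient on the terminal alkyne carbon (the vinylogous acceptor position), so these two join first and the siloxy carbon ends para to the chromone-bearing carbon, with the aryl group ortho to oxygen and meta to the chromone. The 2,6-bis(benzyloxy)aryl group is twisted out of the diene plane by its ortho substituents and so cannot compete as a directing donor. The step also needs chemoselectivity for the alkyne over the C2=C3 bond of the pyranone, which the unhindered terminal alkyne and the loss of pyranone conjugation on attack at C2=C3 should secure. Acid is excluded so that the enol silane survives and no stepwise Mukaiyama–Michael path opens.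

Step 15
Reactants: 22 5,7-bis(benzyloxy)-2-{5-[2,6-bis(benzyloxy)-4-(methoxymethoxy)phenyl]-4-(tert-butyldimethylsilyloxy)cyclohexa-1,4-dien-1-yl}-4H-chromen-4-one
Product: 23 5,7-bis(benzyloxy)-2-{3-[2,6-bis(benzyloxy)-4-(methoxymethoxy)phenyl]-4-(tert-butyldimethylsilyloxy)phenyl}-4H-chromen-4-one
Conditions: DDQ (1.1 equiv), toluene, 0 °C to rt
Reagents that add atoms: none
Why: Quinone dehydrogenation. Hydride is taken from a doubly allylic CH2 group and a proton is then lost, which aromatises the 1,4-cyclohexadiene and turns the enol silane into an aryl silyl ether. Unsubstituted benzyl ethers and the acetal are not attacked at this temperature.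

Step 16
Reactants: 23 5,7-bis(benzyloxy)-2-{3-[2,6-bis(benzyloxy)-4-(methoxymethoxy)phenyl]-4-(tert-butyldimethylsilyloxy)phenyl}-4H-chromen-4-one
Product: 25 5,7-bis(benzyloxy)-2-{3-[2,6-bis(benzyloxy)-4-(methoxymethoxy)phenyl]-4-methoxyphenyl}-4H-chromen-4-one, via C4' phenol 24 (not isolated)
Conditions: CsF, MeI, DMF, rt
Reagents that add atoms: iodomethane, CI
Why: Fluoride cleaves the aryl silyl ether and the caesium phenoxide is methylated in the same flask (Williamson etherification). It is the only free phenol in the molecule, so the methyl group can go nowhere else.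

Step 17
Reactants: 25 5,7-bis(benzyloxy)-2-{3-[2,6-bis(benzyloxy)-4-(methoxymethoxy)phenyl]-4-methoxyphenyl}-4H-chromen-4-one
Product: 26 5,7-bis(benzyloxy)-2-{3-[2,6-bis(benzyloxy)-3-iodo-4-(methoxymethoxy)phenyl]-4-methoxyphenyl}-4H-chromen-4-one
Conditions: N-iodosuccinimide (1.05 equiv), MeCN/CH2Cl2, 0 °C to rt, dark
Reagents that add atoms: N-iodosuccinimide, O=C1CCC(=O)N1I
Why: Electrophilic aromatic iodination. The phloroglucinol triether ring is by far the most electron-rich arene and its two free positions are equivalent. Ring A of the chromone is deactivated by the pyranone carbonyl and ring B by the chromone para to its methoxy group.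

Step 18
Reactants: 26 5,7-bis(benzyloxy)-2-{3-[2,6-bis(benzyloxy)-3-iodo-4-(methoxymethoxy)phenyl]-4-methoxyphenyl}-4H-chromen-4-one
Product: 28 2-{3-[3-acetyl-2,6-bis(benzyloxy)-4-hydroxyphenyl]-4-methoxyphenyl}-5,7-bis(benzyloxy)-4H-chromen-4-one, via enol ether 27 (not isolated)
Conditions: tributyl(1-ethoxyvinyl)stannane, Pd(PPh3)4 (cat.), CuI, CsF, DMF, 60 °C; then 2 M aq. HCl, MeOH/THF, 40 °C
Reagents that add atoms: tributyl(1-ethoxyvinyl)stannane, CCCC[Sn](CCCC)(CCCC)C(=C)OCC; water, O
Why: Stille coupling with an acetyl anion equivalent, using copper and fluoride to help transmetalation at the hindered iodide. Dilute acid then hydrolyses the enol ether to the methyl ketone and removes the acetal, which is now ortho to a carbonyl group; the benzyl ethers stay.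

Step 19
Reactants: 28 2-{3-[3-acetyl-2,6-bis(benzyloxy)-4-hydroxyphenyl]-4-methoxyphenyl}-5,7-bis(benzyloxy)-4H-chromen-4-one; 29 4-(benzyloxy)benzoyl chloride
Product: 30 2-acetyl-3,5-bis(benzyloxy)-4-{5-[5,7-bis(benzyloxy)-4-oxo-4H-chromen-2-yl]-2-methoxyphenyl}phenyl 4-(benzyloxy)benzoate
Conditions: pyridine, DMAP (cat.), CH2Cl2, rt
Reagents that add atoms: none
Why: O-acylation of the only free phenol with acyl-transfer catalysis, the first stage of the Baker–Venkataraman flavone synthesis.

Step 20
Reactants: 30 2-acetyl-3,5-bis(benzyloxy)-4-{5-[5,7-bis(benzyloxy)-4-oxo-4H-chromen-2-yl]-2-methoxyphenyl}phenyl 4-(benzyloxy)benzoate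
Product: 32 5,7-bis(benzyloxy)-6-{5-[5,7-bis(benzyloxy)-4-oxo-4H-chromen-2-yl]-2-methoxyphenyl}-2-[4-(benzyloxy)phenyl]-4H-chromen-4-one, via 1,3-diketone 31 (not isolated)
Conditions: t-BuOK, THF, 0 °C to rt; then AcOH, H2SO4 (cat.), 60 °C
Reagents that add atoms: none
Why: Baker–Venkataraman rearrangement: the ketone enolate attacks the neighbouring aryl ester and the aroyl group moves from oxygen to carbon. Acid then cyclises and dehydrates the diketone onto the freed phenol, which is para to the biaryl bond, so only the C6''-linked flavone can form.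

Step 21
Reactants: 32 5,7-bis(benzyloxy)-6-{5-[5,7-bis(benzyloxy)-4-oxo-4H-chromen-2-yl]-2-methoxyphenyl}-2-[4-(benzyloxy)phenyl]-4H-chromen-4-one
Product: 33 5,7-dihydroxy-6-[5-(5,7-dihydroxy-4-oxo-4H-chromen-2-yl)-2-methoxyphenyl]-2-(4-hydroxyphenyl)-4H-chromen-4-one (the target)
Conditions: H2 (1 atm), 10% Pd/C, THF/MeOH, rt
Reagents that add atoms: none
Why: Hydrogenolysis of the five benzyl ethers. The aryl methyl ether is inert, and the pyranone double bonds are reduced far more slowly than benzyl C–O bonds at atmospheric pressure.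

## Compound list

1 | 2,4,6-trihydroxyacetophenone | CC(=O)c1c(O)cc(O)cc1O | starting material
2 | 1-[2,4-bis(benzyloxy)-6-hydroxyphenyl]ethanone | CC(=O)c1c(O)cc(OCc2ccccc2)cc1OCc1ccccc1 | intermediate
3 | diethyl oxalate | CCOC(=O)C(=O)OCC | starting material
4 | ethyl 4-[2,4-bis(benzyloxy)-6-hydroxyphenyl]-2,4-dioxobutanoate | CCOC(=O)C(=O)CC(=O)c1c(O)cc(OCc2ccccc2)cc1OCc1ccccc1 | intermediate (not isolated)
5 | ethyl 5,7-bis(benzyloxy)-4-oxo-4H-chromene-2-carboxylate | CCOC(=O)c1cc(=O)c2c(OCc3ccccc3)cc(OCc3ccccc3)cc2o1 | intermediate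
6 | 5,7-bis(benzyloxy)-2-(hydroxymethyl)-4H-chromen-4-one | OCc1cc(=O)c2c(OCc3ccccc3)cc(OCc3ccccc3)cc2o1 | intermediate
7 | 5,7-bis(benzyloxy)-4-oxo-4H-chromene-2-carbaldehyde | O=Cc1cc(=O)c2c(OCc3ccccc3)cc(OCc3ccccc3)cc2o1 | intermediate
8 | 5,7-bis(benzyloxy)-2-ethynyl-4H-chromen-4-one | C#Cc1cc(=O)c2c(OCc3ccccc3)cc(OCc3ccccc3)cc2o1 | intermediate
9 | 2-bromoresorcinol | Oc1cccc(O)c1Br | starting material
10 | 2-bromo-1,3-bis(tert-butyldimethylsilyloxy)benzene | CC(C)(C)[Si](C)(C)Oc1cccc(O[Si](C)(C)C(C)(C)C)c1Br | intermediate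
11 | 2-[4-bromo-3,5-bis(tert-butyldimethylsilyloxy)phenyl]-4,4,5,5-tetramethyl-1,3,2-dioxaborolane | CC(C)(C)[Si](C)(C)Oc1cc(B2OC(C)(C)C(C)(C)O2)cc(O[Si](C)(C)C(C)(C)C)c1Br | intermediate (not isolated)
12 | 4-bromo-3,5-bis(tert-butyldimethylsilyloxy)phenol | CC(C)(C)[Si](C)(C)Oc1cc(O)cc(O[Si](C)(C)C(C)(C)C)c1Br | intermediate
13 | 2-bromo-1,3-bis(tert-butyldimethylsilyloxy)-5-(methoxymethoxy)benzene | COCOc1cc(O[Si](C)(C)C(C)(C)C)c(Br)c(O[Si](C)(C)C(C)(C)C)c1 | intermediate
14 | 2-bromo-5-(methoxymethoxy)benzene-1,3-diol (formed as its tetrabutylammonium phenoxide) | COCOc1cc(O)c(Br)c(O)c1 | intermediate (not isolated)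
15 | 1,3-bis(benzyloxy)-2-bromo-5-(methoxymethoxy)benzene | COCOc1cc(OCc2ccccc2)c(Br)c(OCc2ccccc2)c1 | intermediate
16 | propylene oxide (racemic) | CC1CO1 | starting material
17 | [2,6-bis(benzyloxy)-4-(methoxymethoxy)phenyl]lithium | [Li]c1c(OCc2ccccc2)cc(OCOC)cc1OCc1ccccc1 | intermediate (not isolated)
18 | rac-1-[2,6-bis(benzyloxy)-4-(methoxymethoxy)phenyl]propan-2-ol | COCOc1cc(OCc2ccccc2)c(CC(C)O)c(OCc2ccccc2)c1 | intermediate
19 | 1-[2,6-bis(benzyloxy)-4-(methoxymethoxy)phenyl]propan-2-one | COCOc1cc(OCc2ccccc2)c(CC(C)=O)c(OCc2ccccc2)c1 | intermediate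
20 | 3-[2,6-bis(benzyloxy)-4-(methoxymethoxy)phenyl]but-3-en-2-one | COCOc1cc(OCc2ccccc2)c(C(=C)C(C)=O)c(OCc2ccccc2)c1 | intermediate
21 | 2-(tert-butyldimethylsilyloxy)-3-[2,6-bis(benzyloxy)-4-(methoxymethoxy)phenyl]buta-1,3-diene | C=C(O[Si](C)(C)C(C)(C)C)C(=C)c1c(OCc2ccccc2)cc(OCOC)cc1OCc1ccccc1 | intermediate
22 | 5,7-bis(benzyloxy)-2-{5-[2,6-bis(benzyloxy)-4-(methoxymethoxy)phenyl]-4-(tert-butyldimethylsilyloxy)cyclohexa-1,4-dien-1-yl}-4H-chromen-4-one | O=c1cc(C2=CCC(O[Si](C)(C)C(C)(C)C)=C(c3c(OCc4ccccc4)cc(OCOC)cc3OCc3ccccc3)C2)oc2cc(OCc3ccccc3)cc(OCc3ccccc3)c12 | intermediate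
23 | 5,7-bis(benzyloxy)-2-{3-[2,6-bis(benzyloxy)-4-(methoxymethoxy)phenyl]-4-(tert-butyldimethylsilyloxy)phenyl}-4H-chromen-4-one | O=c1cc(-c2ccc(O[Si](C)(C)C(C)(C)C)c(-c3c(OCc4ccccc4)cc(OCOC)cc3OCc3ccccc3)c2)oc2cc(OCc3ccccc3)cc(OCc3ccccc3)c12 | intermediate
24 | 5,7-bis(benzyloxy)-2-{3-[2,6-bis(benzyloxy)-4-(methoxymethoxy)phenyl]-4-hydroxyphenyl}-4H-chromen-4-one (formed as its caesium phenoxide) | O=c1cc(-c2ccc(O)c(-c3c(OCc4ccccc4)cc(OCOC)cc3OCc3ccccc3)c2)oc2cc(OCc3ccccc3)cc(OCc3ccccc3)c12 | intermediate (not isolated)
25 | 5,7-bis(benzyloxy)-2-{3-[2,6-bis(benzyloxy)-4-(methoxymethoxy)phenyl]-4-methoxyphenyl}-4H-chromen-4-one | COc1ccc(-c2cc(=O)c3c(OCc4ccccc4)cc(OCc4ccccc4)cc3o2)cc1-c1c(OCc2ccccc2)cc(OCOC)cc1OCc1ccccc1 | intermediate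
26 | 5,7-bis(benzyloxy)-2-{3-[2,6-bis(benzyloxy)-3-iodo-4-(methoxymethoxy)phenyl]-4-methoxyphenyl}-4H-chromen-4-one | COc1ccc(-c2cc(=O)c3c(OCc4ccccc4)cc(OCc4ccccc4)cc3o2)cc1-c1c(OCc2ccccc2)cc(OCOC)c(I)c1OCc1ccccc1 | intermediate
27 | 5,7-bis(benzyloxy)-2-{3-[2,6-bis(benzyloxy)-3-(1-ethoxyvinyl)-4-(methoxymethoxy)phenyl]-4-methoxyphenyl}-4H-chromen-4-one | COc1ccc(-c2cc(=O)c3c(OCc4ccccc4)cc(OCc4ccccc4)cc3o2)cc1-c1c(OCc2ccccc2)cc(OCOC)c(C(=C)OCC)c1OCc1ccccc1 | intermediate (not isolated)
28 | 2-{3-[3-acetyl-2,6-bis(benzyloxy)-4-hydroxyphenyl]-4-methoxyphenyl}-5,7-bis(benzyloxy)-4H-chromen-4-one | COc1ccc(-c2cc(=O)c3c(OCc4ccccc4)cc(OCc4ccccc4)cc3o2)cc1-c1c(OCc2ccccc2)cc(O)c(C(C)=O)c1OCc1ccccc1 | intermediate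
29 | 4-(benzyloxy)benzoyl chloride | O=C(Cl)c1ccc(OCc2ccccc2)cc1 | starting material
30 | 2-acetyl-3,5-bis(benzyloxy)-4-{5-[5,7-bis(benzyloxy)-4-oxo-4H-chromen-2-yl]-2-methoxyphenyl}phenyl 4-(benzyloxy)benzoate | COc1ccc(-c2cc(=O)c3c(OCc4ccccc4)cc(OCc4ccccc4)cc3o2)cc1-c1c(OCc2ccccc2)cc(OC(=O)c2ccc(OCc3ccccc3)cc2)c(C(C)=O)c1OCc1ccccc1 | intermediate
31 | 1-(2,4-bis(benzyloxy)-3-{5-[5,7-bis(benzyloxy)-4-oxo-4H-chromen-2-yl]-2-methoxyphenyl}-6-hydroxyphenyl)-3-[4-(benzyloxy)phenyl]propane-1,3-dione | COc1ccc(-c2cc(=O)c3c(OCc4ccccc4)cc(OCc4ccccc4)cc3o2)cc1-c1c(OCc2ccccc2)cc(O)c(C(=O)CC(=O)c2ccc(OCc3ccccc3)cc2)c1OCc1ccccc1 | intermediate (not isolated)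
32 | 5,7-bis(benzyloxy)-6-{5-[5,7-bis(benzyloxy)-4-oxo-4H-chromen-2-yl]-2-methoxyphenyl}-2-[4-(benzyloxy)phenyl]-4H-chromen-4-one | COc1ccc(-c2cc(=O)c3c(OCc4ccccc4)cc(OCc4ccccc4)cc3o2)cc1-c1c(OCc2ccccc2)cc2oc(-c3ccc(OCc4ccccc4)cc3)cc(=O)c2c1OCc1ccccc1 | intermediate
33 | 5,7-dihydroxy-6-[5-(5,7-dihydroxy-4-oxo-4H-chromen-2-yl)-2-methoxyphenyl]-2-(4-hydroxyphenyl)-4H-chromen-4-one | COc1ccc(-c2cc(=O)c3c(O)cc(O)cc3o2)cc1-c1c(O)cc2oc(-c3ccc(O)cc3)cc(=O)c2c1O | target

## Step count and least certain steps

Total: 21 steps (5 for the dienophile, 8 for the diene, the key step, 7 after it). Longest linear sequence: 16 steps, from 9 through steps 6 to 21.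

**Step 14 (key step).** The alkyne of 8 is activated only vinylogously, and the diene carries two substituents on its inner carbons, one of them bulky. The likely failure is a cycloaddition too slow to compete with oligomerisation of the ethynylchromone and loss of the silyl group from the diene at the required temperature. Erosion of regioselectivity is the smaller risk. The fallback builds ring B with a simple, more reactive alkyne and makes the chromone afterwards. It sets out from 21 and comes back at 25.
- Diene 21 and methyl propiolate in hot toluene should give methyl 5-[2,6-bis(benzyloxy)-4-(methoxymethoxy)phenyl]-4-(tert-butyldimethylsilyloxy)cyclohexa-1,4-diene-1-carboxylate F1.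
- DDQ converts it into methyl 3-[2,6-bis(benzyloxy)-4-(methoxymethoxy)phenyl]-4-(tert-butyldimethylsilyloxy)benzoate F2.
- CsF and MeI give methyl 3-[2,6-bis(benzyloxy)-4-(methoxymethoxy)phenyl]-4-methoxybenzoate F3, the same ester as A7.
- LiOH gives 3-[2,6-bis(benzyloxy)-4-(methoxymethoxy)phenyl]-4-methoxybenzoic acid F4.
- Carbodiimide coupling (EDC·HCl, DMAP) with phenol 2 gives 2-acetyl-3,5-bis(benzyloxy)phenyl 3-[2,6-bis(benzyloxy)-4-(methoxymethoxy)phenyl]-4-methoxybenzoate F5.
- t-BuOK rearranges it to 1-[2,4-bis(benzyloxy)-6-hydroxyphenyl]-3-{3-[2,6-bis(benzyloxy)-4-(methoxymethoxy)phenyl]-4-methoxyphenyl}propane-1,3-dione F6.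
- Catalytic TsOH in warm toluene closes F6 to 25.

**Step 5.** The aldehyde 7 and the enyne product 8 are both acceptors for alkoxide. The likely failure is conjugate addition of methoxide at chromone C2 or at the alkyne terminus, with opening of the pyranone, during the homologation. The fallback brings the alkyne in before the pyranone is closed. It sets out from 2 and comes back at 8.
- The dianion of 2 (LiN(SiMe3)2, THF, –78 °C) is acylated with N-methoxy-N-methyl-3-(triisopropylsilyl)propiolamide to give 1-[2,4-bis(benzyloxy)-6-hydroxyphenyl]-5-(triisopropylsilyl)pent-4-yne-1,3-dione F7.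
- Acid-catalysed cyclodehydration gives 5,7-bis(benzyloxy)-2-[(triisopropylsilyl)ethynyl]-4H-chromen-4-one F8.
- Bu4NF buffered with AcOH removes the silyl group to give 8.

**Step 12.** The benzylic carbon of 19 is flanked by a di-ortho-substituted ring. The likely failure is slow reaction at that carbon, so that methylenation on the methyl side and self-condensation of the product enone compete. The fallback makes the same enone with no regiochemical choice. It sets out from 15 and comes back at 20.
- Aryllithium 17, generated from 15 as in step 10, is added to 3,3-dimethoxybutan-2-one to give rac-2-[2,6-bis(benzyloxy)-4-(methoxymethoxy)phenyl]-3,3-dimethoxybutan-2-ol F9.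
- Burgess reagent dehydrates the tertiary alcohol towards its only β-hydrogens, giving 1,3-bis(benzyloxy)-2-(3,3-dimethoxybut-1-en-2-yl)-5-(methoxymethoxy)benzene F10.
- Pyridinium tosylate in wet acetone hydrolyses the ketal, but not the aryl acetal, to give 20.

**Step 18 (with step 17).** The iodide sits between two alkoxy groups. The likely failure is slow transmetalation, so that protodeiodination overtakes coupling. Over-iodination in step 17 would add to the loss. The fallback installs the acetyl group by electrophilic acylation. It sets out from 25 and comes back at 28.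
- HCl in MeOH removes the acetal to give 5,7-bis(benzyloxy)-2-{3-[2,6-bis(benzyloxy)-4-hydroxyphenyl]-4-methoxyphenyl}-4H-chromen-4-one F11.
- Ac2O with BF3·OEt2 at 0 °C acetylates F11 at either of the two equivalent positions ortho to the phenol (Friedel–Crafts/Fries type), giving 28.
- The weakness of this fallback is possible loss of a peri benzyl group, which is why it is not the first choice.

**Step 20.** The ester and the acetyl group of 30 sit on a fully substituted ring. The likely failure is cleavage of the ester by adventitious hydroxide, returning 28, in place of the acyl shift. The fallback uses the chalcone route. It sets out from 28 and comes back at 32.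
- Claisen–Schmidt condensation of 28 with 4-(benzyloxy)benzaldehyde (KOH, EtOH, rt) gives 5,7-bis(benzyloxy)-2-[3-(2,6-bis(benzyloxy)-3-{(2E)-3-[4-(benzyloxy)phenyl]prop-2-enoyl}-4-hydroxyphenyl)-4-methoxyphenyl]-4H-chromen-4-one F12.
- Catalytic I2 in DMSO at 120 °C cyclises and oxidises F12 to 32.

## Further compounds

F1 | step 14 | methyl 5-[2,6-bis(benzyloxy)-4-(methoxymethoxy)phenyl]-4-(tert-butyldimethylsilyloxy)cyclohexa-1,4-diene-1-carboxylate | COC(=O)C1=CCC(O[Si](C)(C)C(C)(C)C)=C(c2c(OCc3ccccc3)cc(OCOC)cc2OCc2ccccc2)C1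
F2 | step 14 | methyl 3-[2,6-bis(benzyloxy)-4-(methoxymethoxy)phenyl]-4-(tert-butyldimethylsilyloxy)benzoate | COC(=O)c1ccc(O[Si](C)(C)C(C)(C)C)c(-c2c(OCc3ccccc3)cc(OCOC)cc2OCc2ccccc2)c1
F3 | step 14 | methyl 3-[2,6-bis(benzyloxy)-4-(methoxymethoxy)phenyl]-4-methoxybenzoate | COC(=O)c1ccc(OC)c(-c2c(OCc3ccccc3)cc(OCOC)cc2OCc2ccccc2)c1
F4 | step 14 | 3-[2,6-bis(benzyloxy)-4-(methoxymethoxy)phenyl]-4-methoxybenzoic acid | O=C(O)c1ccc(OC)c(-c2c(OCc3ccccc3)cc(OCOC)cc2OCc2ccccc2)c1
F5 | step 14 | 2-acetyl-3,5-bis(benzyloxy)phenyl 3-[2,6-bis(benzyloxy)-4-(methoxymethoxy)phenyl]-4-methoxybenzoate | CC(=O)c1c(OC(=O)c2ccc(OC)c(-c3c(OCc4ccccc4)cc(OCOC)cc3OCc3ccccc3)c2)cc(OCc2ccccc2)cc1OCc1ccccc1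
F6 | step 14 | 1-[2,4-bis(benzyloxy)-6-hydroxyphenyl]-3-{3-[2,6-bis(benzyloxy)-4-(methoxymethoxy)phenyl]-4-methoxyphenyl}propane-1,3-dione | COc1ccc(C(=O)CC(=O)c2c(O)cc(OCc3ccccc3)cc2OCc2ccccc2)cc1-c1c(OCc2ccccc2)cc(OCOC)cc1OCc1ccccc1
F7 | step 5 | 1-[2,4-bis(benzyloxy)-6-hydroxyphenyl]-5-(triisopropylsilyl)pent-4-yne-1,3-dione | CC(C)[Si](C#CC(=O)CC(=O)c1c(O)cc(OCc2ccccc2)cc1OCc1ccccc1)(C(C)C)C(C)C
F8 | step 5 | 5,7-bis(benzyloxy)-2-[(triisopropylsilyl)ethynyl]-4H-chromen-4-one | CC(C)[Si](C#Cc1cc(=O)c2c(OCc3ccccc3)cc(OCc3ccccc3)cc2o1)(C(C)C)C(C)C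
F9 | step 12 | rac-2-[2,6-bis(benzyloxy)-4-(methoxymethoxy)phenyl]-3,3-dimethoxybutan-2-ol | COCOc1cc(OCc2ccccc2)c(C(C)(O)C(C)(OC)OC)c(OCc2ccccc2)c1
F10 | step 12 | 1,3-bis(benzyloxy)-2-(3,3-dimethoxybut-1-en-2-yl)-5-(methoxymethoxy)benzene | COCOc1cc(OCc2ccccc2)c(C(=C)C(C)(OC)OC)c(OCc2ccccc2)c1
F11 | step 18 | 5,7-bis(benzyloxy)-2-{3-[2,6-bis(benzyloxy)-4-hydroxyphenyl]-4-methoxyphenyl}-4H-chromen-4-one | COc1ccc(-c2cc(=O)c3c(OCc4ccccc4)cc(OCc4ccccc4)cc3o2)cc1-c1c(OCc2ccccc2)cc(O)cc1OCc1ccccc1
F12 | step 20 | 5,7-bis(benzyloxy)-2-[3-(2,6-bis(benzyloxy)-3-{(2E)-3-[4-(benzyloxy)phenyl]prop-2-enoyl}-4-hydroxyphenyl)-4-methoxyphenyl]-4H-chromen-4-one | COc1ccc(-c2cc(=O)c3c(OCc4ccccc4)cc(OCc4ccccc4)cc3o2)cc1-c1c(OCc2ccccc2)cc(O)c(C(=O)/C=C/c2ccc(OCc3ccccc3)cc2)c1OCc1ccccc1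
A1 | alternative 1 | 1-{2,4-bis(benzyloxy)-3-[5-(1,3-dioxolan-2-yl)-2-methoxyphenyl]-6-hydroxyphenyl}-3-[4-(benzyloxy)phenyl]prop-2-yn-1-one | COc1ccc(C2OCCO2)cc1-c1c(OCc2ccccc2)cc(O)c(C(=O)C#Cc2ccc(OCc3ccccc3)cc2)c1OCc1ccccc1
A2 | alternative 1 | 3-[4-(benzyloxy)phenyl]propiolic acid | O=C(O)C#Cc1ccc(OCc2ccccc2)cc1
A3 | alternative 1 | 3,5-bis(benzyloxy)-4-[5-(1,3-dioxolan-2-yl)-2-methoxyphenyl]-2-(trimethylsilyl)phenyl trifluoromethanesulfonate | COc1ccc(C2OCCO2)cc1-c1c(OCc2ccccc2)cc(OS(=O)(=O)C(F)(F)F)c([Si](C)(C)C)c1OCc1ccccc1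
A4 | alternative 2 | 2-[4-(benzyloxy)phenyl]-6-[5-(1,3-dioxolan-2-yl)-2-methoxyphenyl]-5-hydroxy-7-(triisopropylsilyloxy)-4H-chromen-4-one | COc1ccc(C2OCCO2)cc1-c1c(O[Si](C(C)C)(C(C)C)C(C)C)cc2oc(-c3ccc(OCc4ccccc4)cc3)cc(=O)c2c1O
A5 | alternative 2 | 2-[4-(benzyloxy)phenyl]-6-(2-diazoacetyl)-4H-pyran-4-one | [N-]=[N+]=CC(=O)c1cc(=O)cc(-c2ccc(OCc3ccccc3)cc2)o1
A6 | alternative 2 | {[5-(1,3-dioxolan-2-yl)-2-methoxyphenyl]ethynyloxy}triisopropylsilane | COc1ccc(C2OCCO2)cc1C#CO[Si](C(C)C)(C(C)C)C(C)C
A7 | alternative 3 | methyl 3-[2,6-bis(benzyloxy)-4-(methoxymethoxy)phenyl]-4-methoxybenzoate | COC(=O)c1ccc(OC)c(-c2c(OCc3ccccc3)cc(OCOC)cc2OCc2ccccc2)c1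
A8 | alternative 3 | methyl coumalate | COC(=O)c1ccc(=O)oc1
A9 | alternative 3 | 1,3-bis(benzyloxy)-2-(methoxyethynyl)-5-(methoxymethoxy)benzene | COC#Cc1c(OCc2ccccc2)cc(OCOC)cc1OCc1ccccc1
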